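**Retrosynthetic overview**

1. The target is reached by debenzylation after a double Mitsunobu esterification (inversion at C6) of a bis-O-benzyl α-truxillic-type diacid with two molecules of 6-epi-incarvilline.
2. The cyclobutane comes from the key step, a nitrogen-deletion ring contraction (1,1-diazene, loss of N2, radical-pair collapse) of a 2,5-cis-3,4-cis pyrrolidine-2,4-dicarboxylate that already carries all four stereocentres.
3. The pyrrolidine comes from an enantioselective exo (3+2) reaction of the glycine imine of O-benzylvanillin (built from catechol) with a Z-4-benzyloxycinnamate (Negishi coupling).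
4. 6-epi-Incarvilline comes from face-selective hydrogenation of a bicyclic diene, made by palladium 6-exo-dig cyclisation of an enol triflate, itself from a cuprate/Mannich three-component coupling on (S)-4-silyloxycyclopentenone.
5. Ring order: in the core, pyrrolidine first, then cyclobutane by contraction; in the amine, cyclopentane (from the enone) first, then piperidine.

Assumption: the (S)-ligand in step 5 is taken to give the (2S,3R,4R,5R) series; if the opposite sense is found, the (R)-ligand is used with no other change.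

**Route**

Step 1
Reactants: 1 catechol
Product: 2 guaiacol (2-methoxyphenol)
Conditions: MeI (1.0 equiv), K2CO3 (1.0 equiv), acetone, reflux; base extraction
Reagents that add atoms: iodomethane, CI
Why: Williamson mono-O-methylation, in which one equivalent of base alkylates mainly the more acidic catechol monoanion, and 2 is separated from neutral veratrole by base extraction.

Step 2
Reactants: 2 guaiacol; 3 glyoxylic acid
Product: 6 vanillin (4-hydroxy-3-methoxybenzaldehyde), via mandelic acid 4 (not isolated), via keto acid 5 (not isolated)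
Conditions: OHCCO2H, NaOH, H2O, 30 °C; then CuSO4 (cat.), air, 95 °C; H2SO4
Reagents that add atoms: none
Why: Electrophilic aromatic hydroxyalkylation of the phenoxide by glyoxylate occurs para to the free OH, and the mandelate is then oxidised and decarboxylated (the guaiacol–glyoxylic acid vanillin process).

Step 3
Reactants: 6 vanillin
Product: 7 4-(benzyloxy)-3-methoxybenzaldehyde
Conditions: BnBr, K2CO3, DMF, 60 °C
Reagents that add atoms: benzyl bromide, BrCc1ccccc1
Why: Williamson benzylation of the phenol, which protects it against the oxidant of step 6.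

Step 4
Reactants: 8 1-(benzyloxy)-4-bromobenzene; 9 ethyl (Z)-3-iodoprop-2-enoate
Product: 12 ethyl (Z)-3-[4-(benzyloxy)phenyl]prop-2-enoate, via aryllithium 10 (not isolated), via arylzinc chloride 11 (not isolated)
Conditions: n-BuLi, THF, −78 °C; ZnCl2, −78 → 0 °C; then 9, Pd(PPh3)4 (3 mol%), THF, rt
Reagents that add atoms: none
Why: Bromine–lithium exchange and transmetalation give an arylzinc that undergoes Negishi coupling with the Z-iodoacrylate with retention of alkene geometry.

Step 5
Reactants: 7 4-(benzyloxy)-3-methoxybenzaldehyde; 13 glycine ethyl ester hydrochloride; 12 ethyl (Z)-3-[4-(benzyloxy)phenyl]prop-2-enoate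
Product: 15 diethyl (2S,3R,4R,5R)-5-[4-(benzyloxy)-3-methoxyphenyl]-3-[4-(benzyloxy)phenyl]pyrrolidine-2,4-dicarboxylate, via imine 14 (not isolated)
Conditions: 7, 13, Et3N, MgSO4, CH2Cl2, rt; filter, evaporate; then 12, [Cu(MeCN)4]PF6 (5 mol%), (S)-DTBM-SEGPHOS (5.5 mol%), Et3N (20 mol%), toluene, 0 °C → rt
Reagents that add atoms: none
Why: Proposed new method: the N,O-chelated monovalent-copper azomethine ylide of 14 adds to Z-enoate 12 in an asynchronous concerted (Michael, then fast Mannich) (3+2) reaction in which the bulky aryl groups of the bisphosphine leave no room under the metal, so both cis substituents of the alkene point away (exo) and the Z geometry is carried into the ring, giving the 2,5-cis-3,4-cis-4,5-trans pyrrolidine with ligand-controlled facial selectivity; the closest known reaction type is the exo-selective copper/bisphosphine-catalysed 1,3-dipolar cycloaddition of glycine aldimines with dialkyl maleates and E-enoates, which has not been shown for Z-β-aryl acrylates.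

Step 6
Reactants: 15 diethyl (2S,3R,4R,5R)-5-[4-(benzyloxy)-3-methoxyphenyl]-3-[4-(benzyloxy)phenyl]pyrrolidine-2,4-dicarboxylate
Product: 17 diethyl (1R,3R)-2-[4-(benzyloxy)phenyl]-4-[4-(benzyloxy)-3-methoxyphenyl]cyclobutane-1,3-dicarboxylate (1α,2α,3β,4β), via isodiazene 16 (not isolated)
Conditions: PhI(OH)OTs (2.5 equiv), H2NCO2NH4 (8 equiv), CF3CH2OH, 80 °C
Reagents that add atoms: none
Why: Nitrogen-deletion ring contraction, in which iodonitrene N-transfer turns the secondary amine into a 1,1-diazene that loses N2 stepwise to a singlet 1,4-biradical, which closes the C2–C5 bond faster than bond rotation, so all four stereocentres are retained (known for 5-aryl-pyrrolidine-2-carboxylates).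

Step 7
Reactants: 17 diethyl (1R,3R)-2-[4-(benzyloxy)phenyl]-4-[4-(benzyloxy)-3-methoxyphenyl]cyclobutane-1,3-dicarboxylate
Product: 18 (1R,3R)-2-[4-(benzyloxy)phenyl]-4-[4-(benzyloxy)-3-methoxyphenyl]cyclobutane-1,3-dicarboxylic acid (1α,2α,3β,4β)
Conditions: LiOH, THF/MeOH/H2O, 40 °C; then 1 M HCl
Reagents that add atoms: lithium hydroxide, [Li+].[OH-]
Why: Saponification by acyl–oxygen cleavage is faster than α-deprotonation of the hindered cyclobutane esters, so the configuration is kept.

Step 8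
Reactants: 19 N-methylprop-2-yn-1-amine; 20 formaldehyde (as paraformaldehyde)
Product: 21 N-(methoxymethyl)-N-methylprop-2-yn-1-amine
Conditions: (CH2O)n, K2CO3, MeOH, rt; distil
Reagents that add atoms: methanol, CO
Why: Condensation of the secondary amine with formaldehyde in methanol gives the N,O-acetal, a storable precursor of the Mannich iminium ion.

Step 9
Reactants: 22 (S)-4-[(tert-butyldimethylsilyl)oxy]cyclopent-2-en-1-one; 21 N-(methoxymethyl)-N-methylprop-2-yn-1-amine
Product: 25 (2R,3S,4S)-4-[(tert-butyldimethylsilyl)oxy]-3-methyl-2-{[methyl(prop-2-yn-1-yl)amino]methyl}cyclopentan-1-one, via lithium enolate 23 (not isolated), via iminium triflate 24 (not isolated)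
Conditions: Me2CuLi (from MeLi, CuI), Et2O, −78 °C; then 24 (from 21, Me3SiOTf, CH2Cl2, 0 °C), −78 → −30 °C
Reagents that add atoms: lithium dimethylcuprate, [Li+].C[Cu-]C
Why: Noyori-type three-component coupling, in which the cuprate adds anti to the silyloxy group and the regiodefined enolate is trapped by the iminium ion (Mannich reaction) anti to the new methyl group, giving the 2,3-trans-3,4-trans ketone.

Step 10
Reactants: 25 (2R,3S,4S)-4-[(tert-butyldimethylsilyl)oxy]-3-methyl-2-{[methyl(prop-2-yn-1-yl)amino]methyl}cyclopentan-1-one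
Product: 27 (3R,4S,5R)-3-[(tert-butyldimethylsilyl)oxy]-4-methyl-5-{[methyl(prop-2-yn-1-yl)amino]methyl}cyclopent-1-en-1-yl trifluoromethanesulfonate, via potassium enolate 26 (not isolated)
Conditions: KN(SiMe3)2, THF, −78 °C; PhNTf2, −78 → −20 °C
Reagents that add atoms: N-phenylbis(trifluoromethanesulfonimide), O=S(=O)(N(c1ccccc1)S(=O)(=O)C(F)(F)F)C(F)(F)F
Why: Kinetic deprotonation at the unhindered CH2 followed by O-triflation gives the less substituted enol triflate, and the low temperature suppresses β-elimination of the silyloxy group.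

Step 11
Reactants: 27 (3R,4S,5R)-3-[(tert-butyldimethylsilyl)oxy]-4-methyl-5-{[methyl(prop-2-yn-1-yl)amino]methyl}cyclopent-1-en-1-yl trifluoromethanesulfonate
Product: 28 (6R,7S,7aS)-6-[(tert-butyldimethylsilyl)oxy]-2,7-dimethyl-4-methylidene-2,3,4,6,7,7a-hexahydro-1H-cyclopenta[c]pyridine
Conditions: Pd(OAc)2 (5 mol%), PPh3 (10 mol%), HCO2Na, DMF, 60 °C
Reagents that add atoms: none
Why: Oxidative addition of zerovalent palladium to the enol triflate, 6-exo-dig syn-carbopalladation of the alkyne and hydride capture from formate (Grigg-type cyclisation–anion capture, a reductive Heck-type reaction) close the piperidine ring.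

Step 12
Reactants: 28 (6R,7S,7aS)-6-[(tert-butyldimethylsilyl)oxy]-2,7-dimethyl-4-methylidene-2,3,4,6,7,7a-hexahydro-1H-cyclopenta[c]pyridine
Product: 30 6-epi-incarvilline [(4R,4aS,6S,7S,7aR)-2,4,7-trimethyloctahydro-1H-cyclopenta[c]pyridin-6-ol], via silyl ether 29 (not isolated)
Conditions: H2 (10 bar), PtO2, EtOAc, rt; filter; then HCl (2 equiv), MeOH, rt; NaOH work-up
Reagents that add atoms: none
Why: Heterogeneous hydrogenation delivers hydrogen to C4a and C4 from the face opposite the allylic silyloxy group and the C1 methylene (the face of H7a), giving the cis-fused ring with H4, H4a and H7a all cis, and acid methanolysis then removes the silyl group.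

Step 13
Reactants: 18 (1R,3R)-2-[4-(benzyloxy)phenyl]-4-[4-(benzyloxy)-3-methoxyphenyl]cyclobutane-1,3-dicarboxylic acid; 30 6-epi-incarvilline
Product: 31 bis[(4R,4aS,6R,7S,7aR)-2,4,7-trimethyloctahydro-1H-cyclopenta[c]pyridin-6-yl] (1R,3R)-2-[4-(benzyloxy)phenyl]-4-[4-(benzyloxy)-3-methoxyphenyl]cyclobutane-1,3-dicarboxylate
Conditions: 30 (2.4 equiv), PPh3, DIAD, THF, 0 °C → rt
Reagents that add atoms: none
Why: Mitsunobu esterification, in which each carboxylate displaces the activated secondary alcohol by SN2 with inversion at C6 (S to R), the coupling mode reported for 6-epi-incarvilline with α-truxillic acids.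

Step 14
Reactants: 31 bis[(4R,4aS,6R,7S,7aR)-2,4,7-trimethyloctahydro-1H-cyclopenta[c]pyridin-6-yl] (1R,3R)-2-[4-(benzyloxy)phenyl]-4-[4-(benzyloxy)-3-methoxyphenyl]cyclobutane-1,3-dicarboxylate
Product: 32 target CNP0331906.2
Conditions: H2 (1 atm), Pd(OH)2/C, MeOH/EtOAc, rt
Reagents that add atoms: none
Why: Hydrogenolysis of the two aryl benzyl ethers leaves the esters, the tertiary amines and the cyclobutane untouched.

**Compound list**

1 | catechol (benzene-1,2-diol) | Oc1ccccc1O | starting material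
2 | guaiacol (2-methoxyphenol) | COc1ccccc1O | intermediate
3 | glyoxylic acid | O=CC(=O)O | starting material
4 | 2-hydroxy-2-(4-hydroxy-3-methoxyphenyl)acetic acid (racemic) | COc1cc(C(O)C(=O)O)ccc1O | intermediate
5 | 2-(4-hydroxy-3-methoxyphenyl)-2-oxoacetic acid | COc1cc(C(=O)C(=O)O)ccc1O | intermediate
6 | vanillin (4-hydroxy-3-methoxybenzaldehyde) | COc1cc(C=O)ccc1O | intermediate
7 | 4-(benzyloxy)-3-methoxybenzaldehyde | COc1cc(C=O)ccc1OCc1ccccc1 | intermediate
8 | 1-(benzyloxy)-4-bromobenzene | Brc1ccc(OCc2ccccc2)cc1 | starting material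
9 | ethyl (Z)-3-iodoprop-2-enoate | CCOC(=O)/C=C\I | starting material
10 | [4-(benzyloxy)phenyl]lithium | [Li]c1ccc(OCc2ccccc2)cc1 | intermediate
11 | [4-(benzyloxy)phenyl]zinc chloride | Cl[Zn]c1ccc(OCc2ccccc2)cc1 | intermediate
12 | ethyl (Z)-3-[4-(benzyloxy)phenyl]prop-2-enoate | CCOC(=O)/C=C\c1ccc(OCc2ccccc2)cc1 | intermediate
13 | glycine ethyl ester hydrochloride | CCOC(=O)CN.Cl | starting material
14 | ethyl N-[(E)-[4-(benzyloxy)-3-methoxyphenyl]methylidene]glycinate | CCOC(=O)C/N=C/c1ccc(OCc2ccccc2)c(OC)c1 | intermediate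
15 | diethyl (2S,3R,4R,5R)-5-[4-(benzyloxy)-3-methoxyphenyl]-3-[4-(benzyloxy)phenyl]pyrrolidine-2,4-dicarboxylate (2,5-cis; 3,4-cis; 4,5-trans) | COc1cc([C@H]2[C@H](C(=O)OCC)[C@H](c3ccc(OCc4ccccc4)cc3)[C@@H](C(=O)OCC)N2)ccc1OCc1ccccc1 | intermediate
16 | 1,1-diazene (isodiazene) of 15, same ring configuration | COc1cc([C@H]2[C@H](C(=O)OCC)[C@H](c3ccc(OCc4ccccc4)cc3)[C@@H](C(=O)OCC)[N+]2=[N-])ccc1OCc1ccccc1 | intermediate
17 | diethyl (1R,3R)-2-[4-(benzyloxy)phenyl]-4-[4-(benzyloxy)-3-methoxyphenyl]cyclobutane-1,3-dicarboxylate (1α,2α,3β,4β: C1 ester cis to the C2 aryl, C3 ester cis to the C4 aryl, aryls trans, esters trans) | COc1cc([C@H]2[C@H](C(=O)OCC)[C@H](c3ccc(OCc4ccccc4)cc3)[C@H]2C(=O)OCC)ccc1OCc1ccccc1 | intermediate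
18 | (1R,3R)-2-[4-(benzyloxy)phenyl]-4-[4-(benzyloxy)-3-methoxyphenyl]cyclobutane-1,3-dicarboxylic acid (1α,2α,3β,4β) | COc1cc([C@H]2[C@H](C(=O)O)[C@H](c3ccc(OCc4ccccc4)cc3)[C@H]2C(=O)O)ccc1OCc1ccccc1 | intermediate
19 | N-methylprop-2-yn-1-amine | CNCC#C | starting material
20 | formaldehyde (used as paraformaldehyde) | C=O | starting material
21 | N-(methoxymethyl)-N-methylprop-2-yn-1-amine | COCN(C)CC#C | intermediate
22 | (S)-4-[(tert-butyldimethylsilyl)oxy]cyclopent-2-en-1-one | O=C1C=C[C@@H](O[Si](C)(C)C(C)(C)C)C1 | starting material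
23 | lithium (3S,4S)-4-[(tert-butyldimethylsilyl)oxy]-3-methylcyclopent-1-en-1-olate | CC(C)(C)[Si](C)(C)O[C@H]1CC([O-])=C[C@@H]1C.[Li+] | intermediate
24 | N-methyl-N-(prop-2-yn-1-yl)methaniminium trifluoromethanesulfonate | C=[N+](C)CC#C.[O-]S(=O)(=O)C(F)(F)F | intermediate
25 | (2R,3S,4S)-4-[(tert-butyldimethylsilyl)oxy]-3-methyl-2-{[methyl(prop-2-yn-1-yl)amino]methyl}cyclopentan-1-one (2,3-trans; 3,4-trans) | CC(C)(C)[Si](C)(C)O[C@H]1CC(=O)[C@@H](CN(C)CC#C)[C@@H]1C | intermediate
26 | potassium (3R,4S,5R)-3-[(tert-butyldimethylsilyl)oxy]-4-methyl-5-{[methyl(prop-2-yn-1-yl)amino]methyl}cyclopent-1-en-1-olate | CC(C)(C)[Si](C)(C)O[C@H]1C=C([O-])[C@@H](CN(C)CC#C)[C@@H]1C.[K+] | intermediate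
27 | (3R,4S,5R)-3-[(tert-butyldimethylsilyl)oxy]-4-methyl-5-{[methyl(prop-2-yn-1-yl)amino]methyl}cyclopent-1-en-1-yl trifluoromethanesulfonate | CC(C)(C)[Si](C)(C)O[C@H]1C=C(OS(=O)(=O)C(F)(F)F)[C@@H](CN(C)CC#C)[C@@H]1C | intermediate
28 | (6R,7S,7aS)-6-[(tert-butyldimethylsilyl)oxy]-2,7-dimethyl-4-methylidene-2,3,4,6,7,7a-hexahydro-1H-cyclopenta[c]pyridine | CC(C)(C)[Si](C)(C)O[C@H]1C=C2C(=C)CN(C)C[C@H]2[C@@H]1C | intermediate
29 | (4R,4aS,6S,7S,7aR)-6-[(tert-butyldimethylsilyl)oxy]-2,4,7-trimethyloctahydro-1H-cyclopenta[c]pyridine | CC(C)(C)[Si](C)(C)O[C@H]1C[C@@H]2[C@@H](CN(C)C[C@@H]2C)[C@@H]1C | intermediate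
30 | 6-epi-incarvilline, (4R,4aS,6S,7S,7aR)-2,4,7-trimethyloctahydro-1H-cyclopenta[c]pyridin-6-ol | O[C@H]1C[C@@H]2[C@@H](CN(C)C[C@@H]2C)[C@@H]1C | intermediate
31 | bis[(4R,4aS,6R,7S,7aR)-2,4,7-trimethyloctahydro-1H-cyclopenta[c]pyridin-6-yl] (1R,3R)-2-[4-(benzyloxy)phenyl]-4-[4-(benzyloxy)-3-methoxyphenyl]cyclobutane-1,3-dicarboxylate (1α,2α,3β,4β) | COc1cc([C@H]2[C@H](C(=O)O[C@@H]3C[C@@H]4[C@@H](CN(C)C[C@@H]4C)[C@@H]3C)[C@H](c3ccc(OCc4ccccc4)cc3)[C@H]2C(=O)O[C@@H]2C[C@@H]3[C@@H](CN(C)C[C@@H]3C)[C@@H]2C)ccc1OCc1ccccc1 | intermediate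
32 | CNP0331906.2, bis[(4R,4aS,6R,7S,7aR)-2,4,7-trimethyloctahydro-1H-cyclopenta[c]pyridin-6-yl] (1R,3R)-2-(4-hydroxyphenyl)-4-(4-hydroxy-3-methoxyphenyl)cyclobutane-1,3-dicarboxylate (1α,2α,3β,4β) | COc1cc([C@H]2[C@H](C(=O)O[C@@H]3C[C@@H]4[C@@H](CN(C)C[C@@H]4C)[C@@H]3C)[C@H](c3ccc(O)cc3)[C@H]2C(=O)O[C@@H]2C[C@@H]3[C@@H](CN(C)C[C@@H]3C)[C@@H]2C)ccc1O | target

**Summary**

Total step count: 14. Longest linear sequence: 8 steps (1, 2, 3, 5, 6, 7, 13, 14).

**Steps most likely to fail, with fallbacks**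

Step 5 (proposed new exo cycloaddition of a Z-cinnamate). The alkene may be too unreactive, may isomerise to E under the basic conditions, or may react endo. The fallback uses known chemistry and sets out from 8, with 7 and 13 as before. A Heck reaction of 8 with ethyl acrylate (Pd(OAc)2, P(o-tol)3, Et3N, DMF, 100 °C) gives ethyl (E)-3-[4-(benzyloxy)phenyl]prop-2-enoate F1. Imine 14 and F1 then react in the endo-selective AgOAc/QUINAP/i-Pr2NEt cycloaddition reported for cinnamate esters, using the ligand enantiomer that gives the (2S,5R) series, to give diethyl (2S,3R,4S,5R)-5-[4-(benzyloxy)-3-methoxyphenyl]-3-[4-(benzyloxy)phenyl]pyrrolidine-2,4-dicarboxylate F2. Heating F2 with DBU in toluene equilibrates the C4 ester, which lies between two aryl-bearing carbons and is cis to one of them either way, so roughly a 1:1 mixture is expected. The 4-epimer is 15; it is separated by chromatography and F2 is recycled. The fallback comes back to the route at 15.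

Step 6 (ring contraction). The two electron-rich aryl ethers may be attacked by the hypervalent iodine oxidant in trifluoroethanol, and β-fragmentation of the biradical to two cinnamates may cut the yield. The fallback sets out from 15. It is converted with 1-(azidosulfonyl)-2,3-dimethylimidazolium triflate (MeCN, 0 °C) into the sulfamoyl azide diethyl (2S,3R,4R,5R)-1-(azidosulfonyl)-5-[4-(benzyloxy)-3-methoxyphenyl]-3-[4-(benzyloxy)phenyl]pyrrolidine-2,4-dicarboxylate F3. Thermolysis of F3 in dioxane at 120 °C gives the same isodiazene 16 by a Curtius-type shift with loss of SO2, without any oxidant, and 16 loses N2 to give the cyclobutane. The fallback comes back to the route at 17.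

Step 11 (palladium cyclisation with hydride capture). The vinylpalladium intermediate may be reduced before it cyclises, or the terminal alkyne may couple intermolecularly. The fallback sets out from 27. α-Selective hydrostannation of the terminal alkyne (Bu3SnH, Mo(CO)3(CNtBu)3 cat., THF, 55 °C) gives (3R,4S,5R)-3-[(tert-butyldimethylsilyl)oxy]-4-methyl-5-({methyl[2-(tributylstannyl)prop-2-en-1-yl]amino}methyl)cyclopent-1-en-1-yl trifluoromethanesulfonate F4. Intramolecular Stille coupling of F4 (Pd(PPh3)4, LiCl, CuCl, DMSO, 60 °C) forms the C4–C4a bond. The fallback comes back to the route at 28.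

**Further compounds**

F1 | step 5 | ethyl (E)-3-[4-(benzyloxy)phenyl]prop-2-enoate | CCOC(=O)/C=C/c1ccc(OCc2ccccc2)cc1
F2 | step 5 | diethyl (2S,3R,4S,5R)-5-[4-(benzyloxy)-3-methoxyphenyl]-3-[4-(benzyloxy)phenyl]pyrrolidine-2,4-dicarboxylate | COc1cc([C@H]2[C@@H](C(=O)OCC)[C@H](c3ccc(OCc4ccccc4)cc3)[C@@H](C(=O)OCC)N2)ccc1OCc1ccccc1
F3 | step 6 | diethyl (2S,3R,4R,5R)-1-(azidosulfonyl)-5-[4-(benzyloxy)-3-methoxyphenyl]-3-[4-(benzyloxy)phenyl]pyrrolidine-2,4-dicarboxylate | COc1cc([C@H]2[C@H](C(=O)OCC)[C@H](c3ccc(OCc4ccccc4)cc3)[C@@H](C(=O)OCC)N2S(=O)(=O)N=[N+]=[N-])ccc1OCc1ccccc1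
F4 | step 11 | (3R,4S,5R)-3-[(tert-butyldimethylsilyl)oxy]-4-methyl-5-({methyl[2-(tributylstannyl)prop-2-en-1-yl]amino}methyl)cyclopent-1-en-1-yl trifluoromethanesulfonate | CC(C)(C)[Si](C)(C)O[C@H]1C=C(OS(=O)(=O)C(F)(F)F)[C@@H](CN(C)CC(=C)[Sn](CCCC)(CCCC)CCCC)[C@@H]1C
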